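**Retrosynthetic overview**
The strategy rests on C8, the methyl-bearing CH between the benzylic C7 on ring A and the ether oxygen to C4' of ring B: with C7 as a ketone, C8–H is acidic and C8 is stereolabile, while C7 is a prochiral aryl ketone.
Disconnections: the allylic alcohol comes from the E-enoate; the C7–OH/C8–H pair comes from a racemic alpha-aryloxy ketone by asymmetric transfer hydrogenation under dynamic kinetic resolution; the C8–O–C4' ether comes from an alpha-bromo ketone and methyl sinapate.
The ring A half is built from 3,4,5-trimethoxybenzaldehyde and ethylmagnesium bromide, the ring B half from syringaldehyde by Wittig olefination.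
Both benzene rings are bought and no ring is formed; the order is ring A side chain, ring B acrylate, ether union, both stereocentres in one step, ester reduction.

Key step: step 6

Remark on the chemistry: neolignan numbering is used (C7 is the benzylic carbinol carbon, C8 the methyl-bearing ether carbon), and CIP analysis of the given SMILES gives 7R,8R, the threo isomer. RuCl[(S,S)-teth-TsDPEN] denotes the chlororuthenium complex of (S,S)-N-tosyl-N'-(3-phenylpropyl)-1,2-diphenylethane-1,2-diamine, in which the tether phenyl is the eta6-arene.

**Step 1**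
Reactants: 1 3,4,5-trimethoxybenzaldehyde; 2 ethylmagnesium bromide
Product: 3 racemic 1-(3,4,5-trimethoxyphenyl)propan-1-ol
Conditions: EtMgBr (1.2 equiv), THF, 0 °C to rt; aq NH4Cl
Reagents that add atoms: none
Why: Grignard 1,2-addition to an unhindered aromatic aldehyde, the racemic carbinol centre being erased by the oxidation that follows.

**Step 2**
Reactants: 3 racemic 1-(3,4,5-trimethoxyphenyl)propan-1-ol
Product: 4 1-(3,4,5-trimethoxyphenyl)propan-1-one
Conditions: activated MnO2 (10 equiv), CH2Cl2, rt
Reagents that add atoms: none
Why: Heterogeneous MnO2 oxidation of a benzylic alcohol, which should stop cleanly at the aryl ketone and leave the aryl methyl ethers alone.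

**Step 3**
Reactants: 4 1-(3,4,5-trimethoxyphenyl)propan-1-one
Product: 5 racemic 2-bromo-1-(3,4,5-trimethoxyphenyl)propan-1-one
Conditions: CuBr2 (2.1 equiv), EtOAc/CHCl3 1:1, reflux
Reagents that add atoms: copper dibromide, Br[Cu]Br
Why: Alpha-bromination of an aryl ketone through its copper-bound enol (King–Ostrum conditions), which should put bromine only on the enolisable C8 and not on the electron-rich ring, whose two open positions sit ortho to the deactivating acyl group; C8 is formed racemic, as intended.

**Step 4**
Reactants: 6 syringaldehyde (4-hydroxy-3,5-dimethoxybenzaldehyde); 7 methyl (triphenylphosphoranylidene)acetate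
Product: 8 methyl (E)-sinapate (methyl (E)-3-(4-hydroxy-3,5-dimethoxyphenyl)prop-2-enoate)
Conditions: toluene, 90 °C
Reagents that add atoms: none
Why: Wittig olefination with a stabilised ylide, whose reversible addition funnels to the E enoate and whose low basicity tolerates the free phenol.

**Step 5**
Reactants: 5 racemic 2-bromo-1-(3,4,5-trimethoxyphenyl)propan-1-one; 8 methyl (E)-sinapate
Product: 9 racemic methyl (E)-3-[3,5-dimethoxy-4-[[1-oxo-1-(3,4,5-trimethoxyphenyl)propan-2-yl]oxy]phenyl]prop-2-enoate
Conditions: K2CO3 (1.5 equiv), acetone, reflux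
Reagents that add atoms: none
Why: Williamson ether synthesis by SN2 displacement at a bromide activated by the adjacent carbonyl, reactive enough to accept the hindered 2,6-dimethoxyphenoxide and giving the C8–O–C4' ether with C8 racemic, which is what the next step requires.

**Step 6**
Reactants: 9 racemic keto ether enoate
Product: 11 methyl (E)-3-[4-[[(1R,2R)-1-hydroxy-1-(3,4,5-trimethoxyphenyl)propan-2-yl]oxy]-3,5-dimethoxyphenyl]prop-2-enoate, via (R)-configured ketone 10 (not isolated)
Conditions: RuCl[(S,S)-teth-TsDPEN] (2 mol%), Et3N (5 equiv), DBU (0.5 equiv), HCO2H (2.5 equiv, slow addition), DMF, 40 °C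
Reagents that add atoms: none
Why: Proposed new method: the closest known reaction type is the Noyori–Ikariya asymmetric transfer hydrogenation under dynamic kinetic resolution of racemic benzoin (to threo-hydrobenzoin) and of alpha-fluoro aryl ketones, not shown for an acyclic alpha-aryloxy alpha-methyl aryl ketone; mechanistically, free amine (DBU, Et3N) removes the C8 proton, acidified by the C7 carbonyl and the aryloxy oxygen to roughly the level of an alpha-fluoro ketone, so the two enantiomers of 9 interconvert through the planar enol, while the Ru–H/N–H form of the catalyst, regenerated from formate with irreversible loss of CO2, passes hydride and proton to the C7 carbonyl in an outer-sphere six-membered transition state. C7 is set by the catalyst: the CH/pi contact between the eta6-arene and the trimethoxyphenyl ring orients the ketone so that the (S,S) ligand delivers hydride to the Si face, giving 7R in the same spatial sense in which this ligand series gives (S)-1-phenylethanol and (R,R)-hydrobenzoin. C8 is set by selection among the equilibrating enantiomers: the metal never binds the ether oxygen, so there is no chelate, and on that face only the R ketone 10 can hold the polar Felkin–Anh geometry (C8–OAr anti to the forming C7–H bond, C8–H and not C8–CH3 beside the incoming hydride), so 10 should be consumed fast and the S ketone returned through the enol, giving the threo (7R,8R) product. The step needs face selectivity at C7, C8 epimerisation that outruns reduction of the slow enantiomer, and reduction of the ketone only; these rest on the aryl ketone/arene contact, on slow formic acid addition that leaves DBU largely unprotonated together with the bulk of the 2,6-dimethoxyaryl ether that retards the mismatched reduction, and on the preference of the bifunctional hydride for a polar C=O over the electron-rich cinnamate C=C and the ester. No ring is closed.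

**Step 7**
Reactants: 11 (7R,8R)-threo hydroxy ether enoate
Product: 13 (1R,2R)-2-[4-[(E)-3-hydroxyprop-1-enyl]-2,6-dimethoxyphenoxy]-1-(3,4,5-trimethoxyphenyl)propan-1-ol (CNP0196275.1), via threo hydroxy enal 12 (not isolated)
Conditions: i-Bu2AlH (4.5 equiv), CH2Cl2, −78 to −20 °C; aq potassium sodium tartrate
Reagents that add atoms: none
Why: DIBAL-H 1,2-reduction of an alpha,beta-unsaturated ester to the allylic alcohol by way of the enal, the first equivalent being spent on the C7 hydroxyl (carried as its aluminate), with neither stereocentre epimerisable (C8 is no longer alpha to a carbonyl) and the E alkene untouched.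

**Compound list**
1 | 3,4,5-trimethoxybenzaldehyde | COc1cc(C=O)cc(OC)c1OC | starting material
2 | ethylmagnesium bromide | CC[Mg]Br | starting material
3 | racemic 1-(3,4,5-trimethoxyphenyl)propan-1-ol | CCC(O)c1cc(OC)c(OC)c(OC)c1 | intermediate
4 | 1-(3,4,5-trimethoxyphenyl)propan-1-one | CCC(=O)c1cc(OC)c(OC)c(OC)c1 | intermediate
5 | racemic 2-bromo-1-(3,4,5-trimethoxyphenyl)propan-1-one | CC(Br)C(=O)c1cc(OC)c(OC)c(OC)c1 | intermediate
6 | syringaldehyde | COc1cc(C=O)cc(OC)c1O | starting material
7 | methyl (triphenylphosphoranylidene)acetate | COC(=O)C=P(c1ccccc1)(c1ccccc1)c1ccccc1 | starting material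
8 | methyl (E)-sinapate | COC(=O)/C=C/c1cc(OC)c(O)c(OC)c1 | intermediate
9 | racemic methyl (E)-3-[3,5-dimethoxy-4-[[1-oxo-1-(3,4,5-trimethoxyphenyl)propan-2-yl]oxy]phenyl]prop-2-enoate | COc1cc(C(=O)C(C)Oc2c(OC)cc(/C=C/C(=O)OC)cc2OC)cc(OC)c1OC | intermediate
10 | methyl (E)-3-[3,5-dimethoxy-4-[[(2R)-1-oxo-1-(3,4,5-trimethoxyphenyl)propan-2-yl]oxy]phenyl]prop-2-enoate (fast-reacting enantiomer, replenished by epimerisation) | COc1cc(C(=O)[C@@H](C)Oc2c(OC)cc(/C=C/C(=O)OC)cc2OC)cc(OC)c1OC | intermediate (not isolated)
11 | methyl (E)-3-[4-[[(1R,2R)-1-hydroxy-1-(3,4,5-trimethoxyphenyl)propan-2-yl]oxy]-3,5-dimethoxyphenyl]prop-2-enoate | COc1cc([C@@H](O)[C@@H](C)Oc2c(OC)cc(/C=C/C(=O)OC)cc2OC)cc(OC)c1OC | intermediate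
12 | (E)-3-[4-[[(1R,2R)-1-hydroxy-1-(3,4,5-trimethoxyphenyl)propan-2-yl]oxy]-3,5-dimethoxyphenyl]prop-2-enal (present as its O7 aluminate) | COc1cc([C@@H](O)[C@@H](C)Oc2c(OC)cc(/C=C/C=O)cc2OC)cc(OC)c1OC | intermediate (not isolated)
13 | (1R,2R)-2-[4-[(E)-3-hydroxyprop-1-enyl]-2,6-dimethoxyphenoxy]-1-(3,4,5-trimethoxyphenyl)propan-1-ol | COc1cc([C@@H](O)[C@@H](C)Oc2c(OC)cc(/C=C/CO)cc2OC)cc(OC)c1OC | target

**Step count**
Total: 7 steps. Longest linear sequence: 6 steps (steps 1, 2, 3, 5, 6, 7).

**Steps most likely to fail**

Step 6 (proposed new method). C8 epimerisation may be slower than reduction, so the reaction would run as a kinetic resolution and the erythro (7R,8S) isomer would build up; the Felkin preference may also be incomplete. The fallback uses known chemistry and sets out from phenol 8. Ethyl (S)-lactate is converted with MeNH(OMe)·HCl and i-PrMgCl (THF, −20 °C) into (S)-2-hydroxy-N-methoxy-N-methylpropanamide F1. Mitsunobu etherification of 8 with F1 (PPh3, DIAD, THF, 0 °C to rt) inverts the carbinol centre and gives the (R)-aryloxy Weinreb amide F2. Commercial 3,4,5-trimethoxyphenylmagnesium bromide (THF, −40 °C) should attack the chelating amide before the conjugated methyl ester and give ketone 10, now isolated as the single R enantiomer. This is where the fallback comes back to the route: 10 is reduced to 11 with the same (S,S) catalyst in the acidic 5:2 HCO2H/Et3N mixture without added base, the matched pairing, in which no epimerisation is needed or wanted.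

Step 5. SN2 attack of the hindered 2,6-dimethoxyphenoxide at the secondary bromide may be slow, with competing dehydrobromination of 5 to the aryl vinyl ketone and base-induced degradation of the sinapate phenoxide. The fallback reverses the order of ether formation and olefination and sets out from bromo ketone 5. Alkylation of syringaldehyde 6 (K2CO3, DMF, rt), whose phenoxide is less basic and carries no Michael acceptor, gives the racemic keto aldehyde F3. Wittig olefination with ylide 7 (toluene, 80 °C) should take place at the aldehyde only, since stabilised ylides leave aryl ketones alone, and comes back to the route at 9.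

Step 7. Reduction may stall at enal 12 or stray into 1,4-reduction, and the C7 aluminate may gel and trap material. The fallback masks the hydroxyl instead of carrying it as an aluminate and sets out from 11. Silylation (TBSOTf, 2,6-lutidine, CH2Cl2, 0 °C) gives the C7 tert-butyldimethylsilyl ether F4. DIBAL-H (2.5 equiv, CH2Cl2, −78 °C) reduces the enoate of this homogeneous, aprotic substrate to the silyl-protected allylic alcohol F5. Bu4NF (THF, rt) removes the silyl group and comes back to the route at 13.

**Further compounds**
F1 | step 6 | (S)-2-hydroxy-N-methoxy-N-methylpropanamide | C[C@H](O)C(=O)N(C)OC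
F2 | step 6 | methyl (E)-3-[3,5-dimethoxy-4-[[(2R)-1-[methoxy(methyl)amino]-1-oxopropan-2-yl]oxy]phenyl]prop-2-enoate | CON(C)C(=O)[C@@H](C)Oc1c(OC)cc(/C=C/C(=O)OC)cc1OC
F3 | step 5 | racemic 3,5-dimethoxy-4-[[1-oxo-1-(3,4,5-trimethoxyphenyl)propan-2-yl]oxy]benzaldehyde | COc1cc(C(=O)C(C)Oc2c(OC)cc(C=O)cc2OC)cc(OC)c1OC
F4 | step 7 | methyl (E)-3-[4-[[(1R,2R)-1-[tert-butyl(dimethyl)silyl]oxy-1-(3,4,5-trimethoxyphenyl)propan-2-yl]oxy]-3,5-dimethoxyphenyl]prop-2-enoate | COc1cc([C@@H](O[Si](C)(C)C(C)(C)C)[C@@H](C)Oc2c(OC)cc(/C=C/C(=O)OC)cc2OC)cc(OC)c1OC
F5 | step 7 | (E)-3-[4-[[(1R,2R)-1-[tert-butyl(dimethyl)silyl]oxy-1-(3,4,5-trimethoxyphenyl)propan-2-yl]oxy]-3,5-dimethoxyphenyl]prop-2-en-1-ol | COc1cc([C@@H](O[Si](C)(C)C(C)(C)C)[C@@H](C)Oc2c(OC)cc(/C=C/CO)cc2OC)cc(OC)c1OC
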